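**Retrosynthetic overview**

1. C40 = ε-C15 aldehyde 21 + C10 dialdehyde 31 + acetylenic β-C15 phosphonium salt 30: Wittig at C11'=C12' (last) and at C11=C12; Sonogashira at C6–C7 (enol triflate of actinol + enynol 1, which also supplies C3'–C7' of the ε half).
2. ε ring: the C4'=C5' double bond lies between the O-bearing C3' and the chain-bearing C6', and the two remaining ring atoms, quaternary C1' (gem-dimethyl) and C2' (CH2), are unfunctionalised. This is a cyclohexene (Diels–Alder) retron: diene C3'=C4'–C5'(Me)=C6' (dienyl ester 9) + 2-methyl-1-nitroprop-1-ene as a regiocontrolled isobutene equivalent; C2'–C3' and C6'–C1' form together.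
3. One bought stereocentre (the mandelate of 9) is relayed to C3' and C6' in that event; the nitro group is then removed and the cis adduct is converted to the trans (3'R,6'R) series by Mitsunobu inversion at C3'. C3 comes from (4R,6R)-actinol.
4. Rings: the ε ring is the only ring constructed (step 4); the β ring is carried intact from actinol (steps 12–14).

Key step: step 4

Assumption (chemistry): the (2S)-mandelate of 9 is taken to direct the dienophile to the diene face that is Si at the ester-bearing carbon (approach anti to the phenyl group). This sense is assumed, not derived; if the bias is opposite, the commercial (2R)-acid is used instead, all else unchanged.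

**Route**

Step 1
Reactants: 1 (2E)-3-methylpent-2-en-4-yn-1-ol; 2 4-methoxybenzyl chloride
Product: 3 1-methoxy-4-({[(2E)-3-methylpent-2-en-4-yn-1-yl]oxy}methyl)benzene
Conditions: NaH (1.05 equiv), 2, Bu4NI (cat.), THF/DMF, 0 °C → rt
Reagents that add atoms: 4-methoxybenzyl chloride, COc1ccc(CCl)cc1
Why: Williamson etherification of the primary allylic alkoxide; one equivalent of NaH leaves the much less acidic alkyne C–H untouched.

Step 2
Reactants: 3; 4 pinacolborane; 5 potassium hydrogen difluoride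
Product: 7 potassium trifluoro{(1E,3E)-5-[(4-methoxybenzyl)oxy]-3-methylpenta-1,3-dien-1-yl}borate, via dienyl pinacol boronate 6 (not isolated)
Conditions: 4, Cp2Zr(H)Cl (cat.), Et3N (cat.), CH2Cl2, rt; then aq. KHF2, MeOH, rt
Reagents that add atoms: pinacolborane, CC1(C)OBOC1(C)C; potassium hydrogen difluoride, [K+].[F-].F
Why: Zirconium-catalysed syn-hydroboration of the terminal alkyne of the conjugated enyne puts boron on the terminal carbon and fixes the new (1E) alkene while the existing (3E) alkene is untouched, and KHF2 then exchanges pinacol for fluoride (trifluoroborate formation).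

Step 3
Reactants: 7; 8 (2S)-2-methoxy-2-phenylacetic acid
Product: 9 (1E,3E)-5-[(4-methoxybenzyl)oxy]-3-methylpenta-1,3-dien-1-yl (2S)-2-methoxy-2-phenylacetate
Conditions: 8 (1.2 equiv), CuBr (cat.), DMAP (cat.), 4 Å MS, O2 (1 atm), MeCN, 40 °C
Reagents that add atoms: (2S)-2-methoxy-2-phenylacetic acid, CO[C@H](C(=O)O)c1ccccc1
Why: Copper-catalysed oxidative C(sp2)–O coupling of an alkenyltrifluoroborate with a carboxylic acid (Chan–Lam-type enol ester synthesis) goes with retention of alkene geometry, so the (1E,3E) dienyl ester is obtained without enolate chemistry and without making the racemisation-prone acid chloride.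

Step 4
Reactants: 9; 10 2-methyl-1-nitroprop-1-ene
Product: 11 (1R,4S)-4-{[(4-methoxybenzyl)oxy]methyl}-3,5,5-trimethyl-6-nitrocyclohex-2-en-1-yl (2S)-2-methoxy-2-phenylacetate (ester oxygen and CH2O arm cis; both C6 epimers)
Conditions: 10 (5 equiv), BHT (cat.), CH2Cl2, 12 kbar, 40 °C
Reagents that add atoms: 2-methyl-1-nitroprop-1-ene, CC(C)=C[N+](=O)[O-]
Why: Concerted but asynchronous normal-demand Diels–Alder cycloaddition of the electron-rich dienyl ester to the nitroalkene, the closest known type being thermal or high-pressure additions of β,β-disubstituted nitroalkenes to 1-oxygenated dienes in which nitro is a removable regiochemical control element. The ε ring is closed as a six-membered carbocycle by intermolecular suprafacial [4+2] addition, the diene terminus C6' bonding to the nitroalkene β-carbon (future C1') and C3' to the nitro-bearing carbon (future C2'). The (1E,3E) geometry fixes C3'–O and C6'–C7' cis, and the absolute sense at both centres is relayed from the single mandelate stereocentre, whose aryl group shields one diene face. Regioselectivity is required and is secured by matched polarisation: acyloxy at C3' and methyl at C5' make C6' the nucleophilic terminus, and the β-carbon of the nitroalkene is the electrophilic one. The endo/exo ratio at C2' does not matter because that centre is erased in step 5, and no Lewis acid is used so that the nitroalkene does not react as a heterodiene. High pressure offsets the congestion of forming the C6'–C1' bond next to a quaternary carbon.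

Step 5
Reactants: 11
Product: 12 (1S,4R)-4-{[(4-methoxybenzyl)oxy]methyl}-3,5,5-trimethylcyclohex-2-en-1-yl (2S)-2-methoxy-2-phenylacetate (cis)
Conditions: Bu3SnH (5 equiv, 1 M), AIBN (portions), toluene, 110 °C
Reagents that add atoms: none
Why: Radical denitration (stannyl radical adds to the nitro oxygen, C–N homolysis gives the secondary radical next to the quaternary carbon, hydrogen transfer from the stannane) erases the nitro-bearing centre so both epimers converge; the high stannane concentration keeps hydrogen transfer ahead of 1,2-acyloxy shift, and the minor facial diastereomer is removed by chromatography here.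

Step 6
Reactants: 12
Product: 13 (1S,4R)-4-{[(4-methoxybenzyl)oxy]methyl}-3,5,5-trimethylcyclohex-2-en-1-ol (cis)
Conditions: K2CO3, MeOH, 0 °C → rt
Reagents that add atoms: none
Why: Base-catalysed transesterification frees the allylic alcohol with both ring stereocentres untouched and returns the auxiliary as its methyl ester.

Step 7
Reactants: 13; 14 benzoic acid
Product: 15 (1R,4R)-4-{[(4-methoxybenzyl)oxy]methyl}-3,5,5-trimethylcyclohex-2-en-1-yl benzoate (trans)
Conditions: 14, PPh3, DIAD, THF, 0 °C → rt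
Reagents that add atoms: benzoic acid, OC(=O)c1ccccc1
Why: Mitsunobu esterification inverts the carbinol centre by SN2 displacement of the oxyphosphonium group and so turns the cis adduct into the trans (3'R,6'R) relationship of the target; SN2' attack is disfavoured because the distal alkene carbon is fully substituted.

Step 8
Reactants: 15
Product: 16 (1R,4R)-4-(hydroxymethyl)-3,5,5-trimethylcyclohex-2-en-1-yl benzoate
Conditions: DDQ, CH2Cl2/pH 7 buffer, 0 °C
Reagents that add atoms: none
Why: Oxidative cleavage of the electron-rich 4-methoxybenzyl ether (benzylic hydride abstraction, hydrolysis of the oxocarbenium ion) leaves the benzoate and the trisubstituted alkene untouched.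

Step 9
Reactants: 16
Product: 17 (1R,4R)-4-formyl-3,5,5-trimethylcyclohex-2-en-1-yl benzoate
Conditions: DMP (triacetoxy periodinane), NaHCO3, CH2Cl2, 0 °C; used crude
Reagents that add atoms: none
Why: Buffered periodinane oxidation stops at the aldehyde under non-basic conditions, which protects the α-stereocentre of this β,γ-unsaturated aldehyde.

Step 10
Reactants: 17; 18 diethyl [(2E)-3-cyano-2-methylprop-2-en-1-yl]phosphonate
Product: 19 (1R,4R)-4-[(1E,3E)-4-cyano-3-methylbuta-1,3-dien-1-yl]-3,5,5-trimethylcyclohex-2-en-1-yl benzoate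
Conditions: 18, NaH (1.0 equiv), THF, 0 °C; then 17, −40 → 0 °C
Reagents that add atoms: diethyl [(2E)-3-cyano-2-methylprop-2-en-1-yl]phosphonate, CCOP(=O)(OCC)C/C(C)=C/C#N
Why: Horner–Wadsworth–Emmons olefination with the preformed, weakly basic vinylogous phosphonate anion forms C7'=C8' E-selectively and brings in the C9' methyl-bearing alkene (minor 9'Z isomer removed by chromatography) with no excess base to epimerise C6'.

Step 11
Reactants: 19
Product: 21 (2E,4E)-5-[(1R,4R)-4-hydroxy-2,6,6-trimethylcyclohex-2-en-1-yl]-3-methylpenta-2,4-dienal, via aldimine 20 (not isolated)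
Conditions: i-Bu2AlH (4 equiv), CH2Cl2, −78 °C; then aq. Rochelle salt, 0 °C
Reagents that add atoms: water, O
Why: i-Bu2AlH adds once to the conjugated nitrile to give an N-aluminium aldimine that hydrolyses to the dienal on work-up, and the same reagent reductively cleaves the benzoate, so the free (3'R)-hydroxy C15 aldehyde results in one operation.

Step 12
Reactants: 22 (4R,6R)-4-hydroxy-2,2,6-trimethylcyclohexan-1-one (actinol); 23 chlorotriethylsilane
Product: 24 (4R,6R)-2,2,6-trimethyl-4-[(triethylsilyl)oxy]cyclohexan-1-one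
Conditions: Et3SiCl, imidazole, CH2Cl2, 0 °C
Reagents that add atoms: chlorotriethylsilane, CC[Si](Cl)(CC)CC
Why: Silylation of the secondary alcohol protects it for the enolisation that follows.

Step 13
Reactants: 24; 25 N-phenylbis(trifluoromethanesulfonimide)
Product: 27 (4R)-2,6,6-trimethyl-4-[(triethylsilyl)oxy]cyclohex-1-en-1-yl trifluoromethanesulfonate, via lithium enolate 26 (not isolated)
Conditions: LiN(i-Pr)2, THF, −78 → 0 °C; then 25, 0 °C → rt
Reagents that add atoms: N-phenylbis(trifluoromethanesulfonimide), FC(F)(F)S(=O)(=O)N(c1ccccc1)S(=O)(=O)C(F)(F)F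
Why: The ketone can enolise only toward the methyl-bearing carbon (the other α-carbon is quaternary) and O-triflation of the lithium enolate gives the tetrasubstituted enol triflate; the methyl stereocentre is erased and the carbinol centre is untouched.

Step 14
Reactants: 27; 1 (2E)-3-methylpent-2-en-4-yn-1-ol
Product: 28 (2E)-3-methyl-5-{(4R)-2,6,6-trimethyl-4-[(triethylsilyl)oxy]cyclohex-1-en-1-yl}pent-2-en-4-yn-1-ol
Conditions: Pd(PPh3)4 (cat.), CuI (cat.), Et3N, DMF, rt
Reagents that add atoms: (2E)-3-methylpent-2-en-4-yn-1-ol, OC/C=C(C)/C#C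
Why: Sonogashira coupling of the hindered enol triflate with the terminal alkyne forms the C6–C7 bond and keeps the (E) trisubstituted alkene of the enynol.

Step 15
Reactants: 28; 29 triphenylphosphine hydrobromide
Product: 30 {(2E)-5-[(4R)-4-hydroxy-2,6,6-trimethylcyclohex-1-en-1-yl]-3-methylpent-2-en-4-yn-1-yl}triphenylphosphonium bromide
Conditions: PPh3·HBr (1.3 equiv), MeOH, 0 °C → rt
Reagents that add atoms: triphenylphosphine hydrobromide, [Br-].c1ccc([PH+](c2ccccc2)c2ccccc2)cc1
Why: The primary allylic alcohol ionises under HBr and is trapped by PPh3 at the primary terminus to give the phosphonium salt, while the acidic methanol solvolyses the triethylsilyl ether.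

Step 16
Reactants: 30; 31 (2E,4E,6E)-2,7-dimethylocta-2,4,6-trienedial
Product: 32 (2E,4E,6E,8E,10E)-13-[(4R)-4-hydroxy-2,6,6-trimethylcyclohex-1-en-1-yl]-2,7,11-trimethyltrideca-2,4,6,8,10-pentaen-12-ynal
Conditions: 31 (2.5 equiv), NaOMe (1.1 equiv), MeOH/CH2Cl2, 0 °C → rt
Reagents that add atoms: (2E,4E,6E)-2,7-dimethylocta-2,4,6-trienedial, O=C/C(C)=C/C=C/C=C(C)/C=O
Why: Wittig olefination of the conjugated ylide with an excess of the symmetric dialdehyde gives mono-condensation and forms C11=C12 mainly E (the hindered Z isomer is removed on crystallisation).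

Step 17
Reactants: 32
Product: 33 (2E,4E,6E,8E,10E)-13-[(4R)-4-hydroxy-2,6,6-trimethylcyclohex-1-en-1-yl]-2,7,11-trimethyltrideca-2,4,6,8,10-pentaen-12-yn-1-ol
Conditions: NaBH4, MeOH/CH2Cl2, 0 °C
Reagents that add atoms: none
Why: Borohydride performs 1,2-reduction of the conjugated aldehyde without touching the polyene or the alkyne.

Step 18
Reactants: 33; 29 triphenylphosphine hydrobromide
Product: 34 {(2E,4E,6E,8E,10E)-13-[(4R)-4-hydroxy-2,6,6-trimethylcyclohex-1-en-1-yl]-2,7,11-trimethyltrideca-2,4,6,8,10-pentaen-12-yn-1-yl}triphenylphosphonium bromide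
Conditions: PPh3·HBr (1.05 equiv), MeOH/CH2Cl2, 0 °C → rt, dark
Reagents that add atoms: triphenylphosphine hydrobromide, [Br-].c1ccc([PH+](c2ccccc2)c2ccccc2)cc1
Why: The polyenylic primary alcohol ionises readily and is trapped by PPh3 at the terminus, while the non-allylic ring alcohol does not ionise.

Step 19
Reactants: 34; 21 (2E,4E)-5-[(1R,4R)-4-hydroxy-2,6,6-trimethylcyclohex-2-en-1-yl]-3-methylpenta-2,4-dienal
Product: 36 (3R,3'R,6'R)-7,8-didehydro-β,ε-carotene-3,3'-diol (target), via 11'-cis isomer 35 (not isolated)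
Conditions: 1,2-epoxybutane, EtOH, reflux, dark; crystallisation
Reagents that add atoms: (2E,4E)-5-[(1R,4R)-4-hydroxy-2,6,6-trimethylcyclohex-2-en-1-yl]-3-methylpenta-2,4-dienal, CC1=C[C@H](O)CC(C)(C)[C@H]1/C=C/C(C)=C/C=O
Why: Wittig olefination under neutral conditions (the epoxide scavenges HBr) forms C11'=C12' without base that could move the ε-ring double bond or epimerise C6', and the warm medium converts the hindered 11'-cis isomer to the all-E polyene; iodine is avoided because the 9Z form of the acetylenic end is thermodynamically competitive.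

**Compound list**

1 | (2E)-3-methylpent-2-en-4-yn-1-ol | OC/C=C(C)/C#C | starting material
2 | 4-methoxybenzyl chloride | COc1ccc(CCl)cc1 | starting material
3 | 1-methoxy-4-({[(2E)-3-methylpent-2-en-4-yn-1-yl]oxy}methyl)benzene | COc1ccc(COC/C=C(C)/C#C)cc1 | intermediate
4 | pinacolborane | CC1(C)OBOC1(C)C | starting material
5 | potassium hydrogen difluoride | [K+].[F-].F | starting material
6 | 2-{(1E,3E)-5-[(4-methoxybenzyl)oxy]-3-methylpenta-1,3-dien-1-yl}-4,4,5,5-tetramethyl-1,3,2-dioxaborolane | COc1ccc(COC/C=C(C)/C=C/B2OC(C)(C)C(C)(C)O2)cc1 | intermediate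
7 | potassium trifluoro{(1E,3E)-5-[(4-methoxybenzyl)oxy]-3-methylpenta-1,3-dien-1-yl}borate | COc1ccc(COC/C=C(C)/C=C/[B-](F)(F)F)cc1.[K+] | intermediate
8 | (2S)-2-methoxy-2-phenylacetic acid | CO[C@H](C(=O)O)c1ccccc1 | starting material
9 | (1E,3E)-5-[(4-methoxybenzyl)oxy]-3-methylpenta-1,3-dien-1-yl (2S)-2-methoxy-2-phenylacetate | COc1ccc(COC/C=C(C)/C=C/OC(=O)[C@@H](OC)c2ccccc2)cc1 | intermediate
10 | 2-methyl-1-nitroprop-1-ene | CC(C)=C[N+](=O)[O-] | starting material
11 | (1R,4S)-4-{[(4-methoxybenzyl)oxy]methyl}-3,5,5-trimethyl-6-nitrocyclohex-2-en-1-yl (2S)-2-methoxy-2-phenylacetate, both C6 epimers | CC1=C[C@@H](OC(=O)[C@@H](OC)c2ccccc2)C([N+](=O)[O-])C(C)(C)[C@H]1COCc1ccc(OC)cc1 | intermediate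
12 | (1S,4R)-4-{[(4-methoxybenzyl)oxy]methyl}-3,5,5-trimethylcyclohex-2-en-1-yl (2S)-2-methoxy-2-phenylacetate | CC1=C[C@@H](OC(=O)[C@@H](OC)c2ccccc2)CC(C)(C)[C@H]1COCc1ccc(OC)cc1 | intermediate
13 | (1S,4R)-4-{[(4-methoxybenzyl)oxy]methyl}-3,5,5-trimethylcyclohex-2-en-1-ol | CC1=C[C@@H](O)CC(C)(C)[C@H]1COCc1ccc(OC)cc1 | intermediate
14 | benzoic acid | OC(=O)c1ccccc1 | starting material
15 | (1R,4R)-4-{[(4-methoxybenzyl)oxy]methyl}-3,5,5-trimethylcyclohex-2-en-1-yl benzoate | CC1=C[C@H](OC(=O)c2ccccc2)CC(C)(C)[C@H]1COCc1ccc(OC)cc1 | intermediate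
16 | (1R,4R)-4-(hydroxymethyl)-3,5,5-trimethylcyclohex-2-en-1-yl benzoate | CC1=C[C@H](OC(=O)c2ccccc2)CC(C)(C)[C@H]1CO | intermediate
17 | (1R,4R)-4-formyl-3,5,5-trimethylcyclohex-2-en-1-yl benzoate | CC1=C[C@H](OC(=O)c2ccccc2)CC(C)(C)[C@H]1C=O | intermediate
18 | diethyl [(2E)-3-cyano-2-methylprop-2-en-1-yl]phosphonate (supplied as an E/Z mixture; E shown) | CCOP(=O)(OCC)C/C(C)=C/C#N | starting material
19 | (1R,4R)-4-[(1E,3E)-4-cyano-3-methylbuta-1,3-dien-1-yl]-3,5,5-trimethylcyclohex-2-en-1-yl benzoate | CC1=C[C@H](OC(=O)c2ccccc2)CC(C)(C)[C@H]1/C=C/C(C)=C/C#N | intermediate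
20 | (1R,4R)-4-[(1E,3E)-5-imino-3-methylpenta-1,3-dien-1-yl]-3,5,5-trimethylcyclohex-2-en-1-ol (present as its aluminium derivative before hydrolysis) | CC1=C[C@H](O)CC(C)(C)[C@H]1/C=C/C(C)=C/C=N | intermediate
21 | (2E,4E)-5-[(1R,4R)-4-hydroxy-2,6,6-trimethylcyclohex-2-en-1-yl]-3-methylpenta-2,4-dienal | CC1=C[C@H](O)CC(C)(C)[C@H]1/C=C/C(C)=C/C=O | intermediate
22 | (4R,6R)-4-hydroxy-2,2,6-trimethylcyclohexan-1-one (actinol) | O=C1[C@H](C)C[C@@H](O)CC1(C)C | starting material
23 | chlorotriethylsilane | CC[Si](Cl)(CC)CC | starting material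
24 | (4R,6R)-2,2,6-trimethyl-4-[(triethylsilyl)oxy]cyclohexan-1-one | O=C1[C@H](C)C[C@@H](O[Si](CC)(CC)CC)CC1(C)C | intermediate
25 | N-phenylbis(trifluoromethanesulfonimide) | FC(F)(F)S(=O)(=O)N(c1ccccc1)S(=O)(=O)C(F)(F)F | starting material
26 | lithium (4R)-2,6,6-trimethyl-4-[(triethylsilyl)oxy]cyclohex-1-en-1-olate | [Li+].[O-]C1=C(C)C[C@@H](O[Si](CC)(CC)CC)CC1(C)C | intermediate
27 | (4R)-2,6,6-trimethyl-4-[(triethylsilyl)oxy]cyclohex-1-en-1-yl trifluoromethanesulfonate | FC(F)(F)S(=O)(=O)OC1=C(C)C[C@@H](O[Si](CC)(CC)CC)CC1(C)C | intermediate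
28 | (2E)-3-methyl-5-{(4R)-2,6,6-trimethyl-4-[(triethylsilyl)oxy]cyclohex-1-en-1-yl}pent-2-en-4-yn-1-ol | OC/C=C(C)/C#CC1=C(C)C[C@@H](O[Si](CC)(CC)CC)CC1(C)C | intermediate
29 | triphenylphosphine hydrobromide | [Br-].c1ccc([PH+](c2ccccc2)c2ccccc2)cc1 | starting material
30 | {(2E)-5-[(4R)-4-hydroxy-2,6,6-trimethylcyclohex-1-en-1-yl]-3-methylpent-2-en-4-yn-1-yl}triphenylphosphonium bromide | c1ccc(cc1)[P+](c1ccccc1)(c1ccccc1)C/C=C(C)/C#CC1=C(C)C[C@@H](O)CC1(C)C.[Br-] | intermediate
31 | (2E,4E,6E)-2,7-dimethylocta-2,4,6-trienedial | O=C/C(C)=C/C=C/C=C(C)/C=O | starting material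
32 | (2E,4E,6E,8E,10E)-13-[(4R)-4-hydroxy-2,6,6-trimethylcyclohex-1-en-1-yl]-2,7,11-trimethyltrideca-2,4,6,8,10-pentaen-12-ynal | O=C/C(C)=C/C=C/C=C(C)/C=C/C=C(\C)C#CC1=C(C)C[C@@H](O)CC1(C)C | intermediate
33 | (2E,4E,6E,8E,10E)-13-[(4R)-4-hydroxy-2,6,6-trimethylcyclohex-1-en-1-yl]-2,7,11-trimethyltrideca-2,4,6,8,10-pentaen-12-yn-1-ol | OC/C(C)=C/C=C/C=C(C)/C=C/C=C(\C)C#CC1=C(C)C[C@@H](O)CC1(C)C | intermediate
34 | {(2E,4E,6E,8E,10E)-13-[(4R)-4-hydroxy-2,6,6-trimethylcyclohex-1-en-1-yl]-2,7,11-trimethyltrideca-2,4,6,8,10-pentaen-12-yn-1-yl}triphenylphosphonium bromide | c1ccc(cc1)[P+](c1ccccc1)(c1ccccc1)C/C(C)=C/C=C/C=C(C)/C=C/C=C(\C)C#CC1=C(C)C[C@@H](O)CC1(C)C.[Br-] | intermediate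
35 | (11'Z)-(3R,3'R,6'R)-7,8-didehydro-β,ε-carotene-3,3'-diol | CC1=C[C@H](O)CC(C)(C)[C@H]1/C=C/C(C)=C/C=C\C(C)=C\C=C\C=C(C)\C=C\C=C(/C)C#CC1=C(C)C[C@@H](O)CC1(C)C | intermediate
36 | (3R,3'R,6'R)-7,8-didehydro-β,ε-carotene-3,3'-diol (all-E) | CC1=C[C@H](O)CC(C)(C)[C@H]1/C=C/C(C)=C/C=C/C(C)=C/C=C/C=C(C)/C=C/C=C(\C)C#CC1=C(C)C[C@@H](O)CC1(C)C | target

**Step count and risks**

Total steps: 19. Longest linear sequence: 12 steps (steps 1–11, then 19); the β branch is 8 steps (12–18, then 19).

The three steps most likely to fail: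

Step 4. The cycloaddition may be sluggish at the congested bond between the substituted diene terminus and the fully substituted nitroalkene carbon, because a dienyl ester is only moderately electron-rich; regio- or facial selectivity may also erode. The fallback sets out from 7 and returns at 12, and it replaces auxiliary control by a more reactive diene followed by resolution through diastereomeric esters. Copper-catalysed coupling of 7 with acetic acid gives the dienyl acetate F1. MeLi (2 equiv, THF, −78 °C) releases the geometrically defined lithium dienolate, which is O-silylated with t-BuMe2SiCl to the (1E,3E)-silyl dienol ether F2. This more electron-rich diene adds 10 thermally (toluene, 110 °C) to give the racemic cis nitro adduct F3. Bu3SnH/AIBN gives the racemic silyl ether F4, and Bu4NF the racemic cis alcohol F5. Esterification with 8 (DCC, cat. DMAP, 0 °C) gives 12 together with its diastereomer F6, and the two are separated by chromatography.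

Step 5. The β-(acyloxy)alkyl radical may undergo 1,2-acyloxy migration toward the allylic position, or C–N homolysis of the secondary nitro group may be slow and reduction at nitrogen may compete. The fallback sets out from 11 and returns at 13; it removes the acyl group before the radical step, so the facial diastereomers are separated at the stage of 11. i-Bu2AlH (CH2Cl2, −78 °C, acidic quench) cleaves the ester without base, avoiding retro-nitroaldol and elimination, and gives the nitro alcohol F7. Et3SiOTf/2,6-lutidine gives the nitro silyl ether F8, whose radical cannot rearrange. Bu3SnH/AIBN gives the silyl ether F9, and Bu4NF gives 13.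

Step 10 (with step 9). The formyl-bearing ring carbon may epimerise, or the ring double bond may migrate into conjugation, during oxidation and basic olefination. The fallback sets out from 16 and returns at 19 with reversed polarity, so that no enolisable aldehyde is ever made on the ring. Mitsunobu thioetherification of 16 with 1-phenyl-1H-tetrazole-5-thiol gives the sulfide F10. Oxidation with (NH4)6Mo7O24/H2O2 (EtOH) gives the sulfone F11. Julia–Kocienski olefination (KN(SiMe3)2, DME, −60 °C) with (2E)-3-methyl-4-oxobut-2-enenitrile F12, made from 3-methylbut-2-enenitrile with SeO2, gives 19.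

Further compounds
F1 | step 4 | (1E,3E)-5-[(4-methoxybenzyl)oxy]-3-methylpenta-1,3-dien-1-yl acetate | COc1ccc(COC/C=C(C)/C=C/OC(C)=O)cc1
F2 | step 4 | tert-butyl({(1E,3E)-5-[(4-methoxybenzyl)oxy]-3-methylpenta-1,3-dien-1-yl}oxy)dimethylsilane | COc1ccc(COC/C=C(C)/C=C/O[Si](C)(C)C(C)(C)C)cc1
F3 | step 4 | rac-(1R,4S)-tert-butyl[(4-{[(4-methoxybenzyl)oxy]methyl}-3,5,5-trimethyl-6-nitrocyclohex-2-en-1-yl)oxy]dimethylsilane, cis, both C6 epimers (one enantiomer drawn) | CC1=C[C@@H](O[Si](C)(C)C(C)(C)C)C([N+](=O)[O-])C(C)(C)[C@H]1COCc1ccc(OC)cc1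
F4 | step 4 | rac-(1S,4R)-tert-butyl[(4-{[(4-methoxybenzyl)oxy]methyl}-3,5,5-trimethylcyclohex-2-en-1-yl)oxy]dimethylsilane, cis (one enantiomer drawn) | CC1=C[C@@H](O[Si](C)(C)C(C)(C)C)CC(C)(C)[C@H]1COCc1ccc(OC)cc1
F5 | step 4 | rac-(1S,4R)-4-{[(4-methoxybenzyl)oxy]methyl}-3,5,5-trimethylcyclohex-2-en-1-ol, cis (one enantiomer drawn) | CC1=C[C@@H](O)CC(C)(C)[C@H]1COCc1ccc(OC)cc1
F6 | step 4 | (1R,4S)-4-{[(4-methoxybenzyl)oxy]methyl}-3,5,5-trimethylcyclohex-2-en-1-yl (2S)-2-methoxy-2-phenylacetate | CC1=C[C@H](OC(=O)[C@@H](OC)c2ccccc2)CC(C)(C)[C@@H]1COCc1ccc(OC)cc1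
F7 | step 5 | (1R,4S)-4-{[(4-methoxybenzyl)oxy]methyl}-3,5,5-trimethyl-6-nitrocyclohex-2-en-1-ol, both C6 epimers | CC1=C[C@@H](O)C([N+](=O)[O-])C(C)(C)[C@H]1COCc1ccc(OC)cc1
F8 | step 5 | (1R,4S)-triethyl[(4-{[(4-methoxybenzyl)oxy]methyl}-3,5,5-trimethyl-6-nitrocyclohex-2-en-1-yl)oxy]silane, both C6 epimers | CC1=C[C@@H](O[Si](CC)(CC)CC)C([N+](=O)[O-])C(C)(C)[C@H]1COCc1ccc(OC)cc1
F9 | step 5 | (1S,4R)-triethyl[(4-{[(4-methoxybenzyl)oxy]methyl}-3,5,5-trimethylcyclohex-2-en-1-yl)oxy]silane | CC1=C[C@@H](O[Si](CC)(CC)CC)CC(C)(C)[C@H]1COCc1ccc(OC)cc1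
F10 | step 10 | (1R,4R)-3,5,5-trimethyl-4-{[(1-phenyl-1H-tetrazol-5-yl)sulfanyl]methyl}cyclohex-2-en-1-yl benzoate | CC1=C[C@H](OC(=O)c2ccccc2)CC(C)(C)[C@H]1CSc1nnnn1-c1ccccc1
F11 | step 10 | (1R,4R)-3,5,5-trimethyl-4-{[(1-phenyl-1H-tetrazol-5-yl)sulfonyl]methyl}cyclohex-2-en-1-yl benzoate | CC1=C[C@H](OC(=O)c2ccccc2)CC(C)(C)[C@H]1CS(=O)(=O)c1nnnn1-c1ccccc1
F12 | step 10 | (2E)-3-methyl-4-oxobut-2-enenitrile | N#C/C=C(C)/C=O
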